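**Retrosynthetic overview**
1. Target ⇒ α-linolenic acid + the (2E,6E)-C20 monocyclic dienol (ester C–O bond, made last).
2. Dienol ⇒ (5E)-C18 methyl ketone by Horner–Wadsworth–Emmons two-carbon olefination and ester reduction (C2=C3).
3. C18 ketone ⇒ C15 tertiary vinyl carbinol by the key Claisen rearrangement ([3,3]-sigmatropic, Saucy–Marbet variant), which makes the C4–C5 bond and the C6=C7 alkene.
4. Vinyl carbinol ⇒ (S)-dihydro-α-ionone ⇒ (S)-α-ionone (vinyl Grignard addition; conjugate reduction).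
5. No ring is formed in the route: the single cyclohexene ring and the single stereocentre are bought in (S)-α-ionone and carried through unchanged.

Assumption: (S)-(−)-α-ionone (≥98% ee) is bought as the single enantiomer; its stereocentre has the same spatial arrangement and descriptor (S) as the ring stereocentre of the target.

**Step 1**
Reactants: 1 (S)-α-ionone [(3E)-4-[(1S)-2,6,6-trimethylcyclohex-2-en-1-yl]but-3-en-2-one]
Product: 3 (S)-dihydro-α-ionone [4-[(1S)-2,6,6-trimethylcyclohex-2-en-1-yl]butan-2-one], via triethylsilyl enol ether 2 (not isolated)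
Conditions: Et3SiH (1.1 equiv), RhCl(PPh3)3 (0.5 mol %), toluene, 60 °C; then K2CO3 (cat.), MeOH, rt
Reagents that add atoms: none
Why: Rh-catalysed 1,4-hydrosilylation (conjugate reduction) reduces only the enone C=C, leaves the hindered trisubstituted ring alkene alone and, being non-basic, cannot epimerise the doubly allylic ring stereocentre through a dienolate, and methanolysis of the silyl enol ether then frees the saturated ketone without forming a new stereocentre.

**Step 2**
Reactants: 3 (S)-dihydro-α-ionone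
Product: 5 3-methyl-5-[(1S)-2,6,6-trimethylcyclohex-2-en-1-yl]pent-1-en-3-ol (both C3 epimers), via bromomagnesium alkoxide 4 (not isolated)
Conditions: CH2=CHMgBr (1.5 equiv), THF, 0 °C; then H2O
Reagents that add atoms: vinylmagnesium bromide, C=C[Mg]Br
Why: Grignard 1,2-addition to the methyl ketone gives the tertiary vinyl carbinol, whose new carbinol centre forms without control (about 1:1), which is harmless because it becomes sp2 in step 3.

**Step 3**
Reactants: 5 3-methyl-5-[(1S)-2,6,6-trimethylcyclohex-2-en-1-yl]pent-1-en-3-ol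
Product: 8 (5E)-6-methyl-8-[(1S)-2,6,6-trimethylcyclohex-2-en-1-yl]oct-5-en-2-one, via mixed methyl ketal 6 (not isolated), via allyl isopropenyl ether 7 (not isolated)
Conditions: 2-methoxypropene (4 equiv), pyridinium p-toluenesulfonate (2 mol %), toluene, sealed tube, 130 °C; E isomer isolated on AgNO3-impregnated SiO2
Reagents that add atoms: 2-methoxypropene, COC(C)=C
Why: In this Saucy–Marbet variant of the Claisen rearrangement, acid-catalysed transetherification gives the allyl isopropenyl ether, whose [3,3]-sigmatropic shift through a chair transition state forms the C3–C4 bond and the C5=C6 alkene of 8, erases the carbinol centre and leaves the ring stereocentre untouched; because methyl and the CH2 chain compete for the equatorial site the E:Z ratio is expected to be only about 3:2, so the E ketone has to be separated.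

**Step 4**
Reactants: 8 (5E)-6-methyl-8-[(1S)-2,6,6-trimethylcyclohex-2-en-1-yl]oct-5-en-2-one
Product: 9 ethyl (2E,6E)-3,7-dimethyl-9-[(1S)-2,6,6-trimethylcyclohex-2-en-1-yl]nona-2,6-dienoate
Conditions: (EtO)2P(O)CH2CO2Et (2 equiv), NaH (2 equiv), THF, 0 °C to 50 °C; SiO2 chromatography
Reagents that add atoms: triethyl phosphonoacetate, CCOC(=O)CP(=O)(OCC)OCC
Why: Horner–Wadsworth–Emmons olefination of the methyl ketone gives mainly the 2E ester (about 4:1 expected), the 2Z isomer separates on silica, and no stereocentre is formed or disturbed.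

**Step 5**
Reactants: 9 ethyl (2E,6E)-3,7-dimethyl-9-[(1S)-2,6,6-trimethylcyclohex-2-en-1-yl]nona-2,6-dienoate
Product: 12 (2E,6E)-3,7-dimethyl-9-[(1S)-2,6,6-trimethylcyclohex-2-en-1-yl]nona-2,6-dien-1-ol, via dienal 10 (not isolated), via aluminium alkoxide 11 (not isolated)
Conditions: iBu2AlH (2.5 equiv), CH2Cl2, −78 °C; then aq. potassium sodium tartrate
Reagents that add atoms: none
Why: Hydride 1,2-reduction of the conjugated ester by iBu2AlH at low temperature stops at the allylic alcohol without conjugate reduction or change of alkene geometry.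

**Step 6**
Reactants: 12 (2E,6E)-3,7-dimethyl-9-[(1S)-2,6,6-trimethylcyclohex-2-en-1-yl]nona-2,6-dien-1-ol; 13 α-linolenic acid [(9Z,12Z,15Z)-octadeca-9,12,15-trienoic acid]
Product: 15 (2E,6E)-3,7-dimethyl-9-[(1S)-2,6,6-trimethylcyclohex-2-en-1-yl]nona-2,6-dien-1-yl (9Z,12Z,15Z)-octadeca-9,12,15-trienoate (CNP0115076.1), via O-acylisourea 14 (not isolated)
Conditions: N,N'-dicyclohexylcarbodiimide (1.2 equiv), 4-(dimethylamino)pyridine (0.1 equiv), CH2Cl2, 0 °C to rt, argon, dark
Reagents that add atoms: none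
Why: Steglich esterification acylates the unhindered primary allylic alcohol under neutral conditions that neither isomerise the skipped (Z,Z,Z)-triene nor ionise the allylic C–O bond, so all alkene geometries and the (S) centre arrive intact.

**Compound list**
1 | (S)-α-ionone, (3E)-4-[(1S)-2,6,6-trimethylcyclohex-2-en-1-yl]but-3-en-2-one | CC(=O)/C=C/[C@@H]1C(C)=CCCC1(C)C | starting material
2 | triethyl({4-[(1S)-2,6,6-trimethylcyclohex-2-en-1-yl]but-2-en-2-yl}oxy)silane (E/Z mixture, not isolated) | CC(O[Si](CC)(CC)CC)=CC[C@@H]1C(C)=CCCC1(C)C | intermediate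
3 | (S)-dihydro-α-ionone, 4-[(1S)-2,6,6-trimethylcyclohex-2-en-1-yl]butan-2-one | CC(=O)CC[C@@H]1C(C)=CCCC1(C)C | intermediate
4 | bromomagnesium 3-methyl-5-[(1S)-2,6,6-trimethylcyclohex-2-en-1-yl]pent-1-en-3-olate (not isolated) | C=CC(C)(O[Mg]Br)CC[C@@H]1C(C)=CCCC1(C)C | intermediate
5 | 3-methyl-5-[(1S)-2,6,6-trimethylcyclohex-2-en-1-yl]pent-1-en-3-ol (both C3 epimers) | C=CC(C)(O)CC[C@@H]1C(C)=CCCC1(C)C | intermediate
6 | (6S)-6-{3-[(2-methoxypropan-2-yl)oxy]-3-methylpent-4-en-1-yl}-1,5,5-trimethylcyclohex-1-ene (mixed methyl ketal, not isolated) | C=CC(C)(OC(C)(C)OC)CC[C@@H]1C(C)=CCCC1(C)C | intermediate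
7 | (6S)-1,5,5-trimethyl-6-[3-methyl-3-(prop-1-en-2-yloxy)pent-4-en-1-yl]cyclohex-1-ene (allyl isopropenyl ether, not isolated) | C=CC(C)(OC(C)=C)CC[C@@H]1C(C)=CCCC1(C)C | intermediate
8 | (5E)-6-methyl-8-[(1S)-2,6,6-trimethylcyclohex-2-en-1-yl]oct-5-en-2-one | CC(=O)CC/C=C(\C)CC[C@@H]1C(C)=CCCC1(C)C | intermediate
9 | ethyl (2E,6E)-3,7-dimethyl-9-[(1S)-2,6,6-trimethylcyclohex-2-en-1-yl]nona-2,6-dienoate | CCOC(=O)/C=C(\C)CC/C=C(\C)CC[C@@H]1C(C)=CCCC1(C)C | intermediate
10 | (2E,6E)-3,7-dimethyl-9-[(1S)-2,6,6-trimethylcyclohex-2-en-1-yl]nona-2,6-dienal (not isolated) | O=C/C=C(\C)CC/C=C(\C)CC[C@@H]1C(C)=CCCC1(C)C | intermediate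
11 | diisobutylaluminium (2E,6E)-3,7-dimethyl-9-[(1S)-2,6,6-trimethylcyclohex-2-en-1-yl]nona-2,6-dien-1-olate (not isolated) | CC(C)C[Al](CC(C)C)OC/C=C(\C)CC/C=C(\C)CC[C@@H]1C(C)=CCCC1(C)C | intermediate
12 | (2E,6E)-3,7-dimethyl-9-[(1S)-2,6,6-trimethylcyclohex-2-en-1-yl]nona-2,6-dien-1-ol | OC/C=C(\C)CC/C=C(\C)CC[C@@H]1C(C)=CCCC1(C)C | intermediate
13 | α-linolenic acid, (9Z,12Z,15Z)-octadeca-9,12,15-trienoic acid | CC/C=C\C/C=C\C/C=C\CCCCCCCC(=O)O | starting material
14 | O-[(9Z,12Z,15Z)-octadeca-9,12,15-trienoyl]-N,N'-dicyclohexylisourea (not isolated) | CC/C=C\C/C=C\C/C=C\CCCCCCCC(=O)OC(=NC1CCCCC1)NC1CCCCC1 | intermediate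
15 | (2E,6E)-3,7-dimethyl-9-[(1S)-2,6,6-trimethylcyclohex-2-en-1-yl]nona-2,6-dien-1-yl (9Z,12Z,15Z)-octadeca-9,12,15-trienoate | CC/C=C\C/C=C\C/C=C\CCCCCCCC(=O)OC/C=C(\C)CC/C=C(\C)CC[C@@H]1C(C)=CCCC1(C)C | target

**Total step count:** 6
**Longest linear sequence:** 6 steps (1 → 15); α-linolenic acid 13 enters in the last step.

**Three steps most likely to fail, with fallbacks**

Step 3 (the rearrangement is reliable, but the E:Z ratio at the new trisubstituted alkene is low and the isomers are hard to separate). The fallback sets out from 3 and comes back at 8, building the alkene by carbometalation and cross-coupling instead. The kinetic enolate of 3 (LiN(iPr)2, THF, −78 °C) is trapped with ClP(O)(OEt)2 to give diethyl 4-[(1S)-2,6,6-trimethylcyclohex-2-en-1-yl]but-1-en-2-yl phosphate F1. More LiN(iPr)2 eliminates phosphate from it to give the terminal alkyne (6S)-6-(but-3-yn-1-yl)-1,5,5-trimethylcyclohex-1-ene F2. Zr-catalysed syn-methylalumination (AlMe3, Cp2ZrCl2, ClCH2CH2Cl, rt) gives the (E)-alkenyldimethylalane F3, and I2 converts it with retention into the (E)-vinyl iodide F4. B-alkyl Suzuki–Miyaura coupling (PdCl2(dppf), K3PO4, DMF/THF/H2O) with 9-[2-(2-methyl-1,3-dioxolan-2-yl)ethyl]-9-borabicyclo[3.3.1]nonane F5, made from 2-methyl-2-vinyl-1,3-dioxolane and 9-borabicyclo[3.3.1]nonane, gives the dioxolane F6. Pyridinium p-toluenesulfonate in wet acetone unmasks the ketone and returns to 8 as the E isomer only.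

Step 4 (olefination of a methyl ketone gives a 2E/2Z mixture). The fallback sets out from 8 and comes back at 9, again by carbometalation. LiN(iPr)2 and ClP(O)(OEt)2 give the diethyl enol phosphate F7, and further LiN(iPr)2 gives the enyne (6S)-1,5,5-trimethyl-6-[(3E)-3-methyloct-3-en-7-yn-1-yl]cyclohex-1-ene F8. Methylalumination (AlMe3, Cp2ZrCl2) gives the (1E,5E)-dienyldimethylalane F9, which is acylated in the same flask with ClCO2Et to give 9 with the 2E geometry fixed by syn addition.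

Step 1 (some 1,2-hydrosilylation or slow turnover would lower yield). The fallback sets out from 1 and comes back at 3 by reduction followed by redox isomerisation. Luche reduction (NaBH4, CeCl3·7H2O, MeOH, 0 °C) gives (S)-α-ionol F10 as a mixture of carbinol epimers. Base-free isomerisation of this allylic alcohol (CpRu(PPh3)2Cl, Et3NHPF6, dioxane, 100 °C) then gives the saturated ketone 3.

**Further compounds**
F1 | step 3 | diethyl 4-[(1S)-2,6,6-trimethylcyclohex-2-en-1-yl]but-1-en-2-yl phosphate | C=C(OP(=O)(OCC)OCC)CC[C@@H]1C(C)=CCCC1(C)C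
F2 | step 3 | (6S)-6-(but-3-yn-1-yl)-1,5,5-trimethylcyclohex-1-ene | C#CCC[C@@H]1C(C)=CCCC1(C)C
F3 | step 3 | dimethyl{(1E)-2-methyl-4-[(1S)-2,6,6-trimethylcyclohex-2-en-1-yl]but-1-en-1-yl}alane | C[Al](C)/C=C(\C)CC[C@@H]1C(C)=CCCC1(C)C
F4 | step 3 | (6S)-6-[(3E)-4-iodo-3-methylbut-3-en-1-yl]-1,5,5-trimethylcyclohex-1-ene | I/C=C(\C)CC[C@@H]1C(C)=CCCC1(C)C
F5 | step 3 | 9-[2-(2-methyl-1,3-dioxolan-2-yl)ethyl]-9-borabicyclo[3.3.1]nonane | CC1(CCB2C3CCCC2CCC3)OCCO1
F6 | step 3 | 2-methyl-2-{(3E)-4-methyl-6-[(1S)-2,6,6-trimethylcyclohex-2-en-1-yl]hex-3-en-1-yl}-1,3-dioxolane | CC1(CC/C=C(\C)CC[C@@H]2C(C)=CCCC2(C)C)OCCO1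
F7 | step 4 | diethyl (5E)-6-methyl-8-[(1S)-2,6,6-trimethylcyclohex-2-en-1-yl]octa-1,5-dien-2-yl phosphate | C=C(OP(=O)(OCC)OCC)CC/C=C(\C)CC[C@@H]1C(C)=CCCC1(C)C
F8 | step 4 | (6S)-1,5,5-trimethyl-6-[(3E)-3-methyloct-3-en-7-yn-1-yl]cyclohex-1-ene | C#CCC/C=C(\C)CC[C@@H]1C(C)=CCCC1(C)C
F9 | step 4 | {(1E,5E)-2,6-dimethyl-8-[(1S)-2,6,6-trimethylcyclohex-2-en-1-yl]octa-1,5-dien-1-yl}dimethylalane | C[Al](C)/C=C(\C)CC/C=C(\C)CC[C@@H]1C(C)=CCCC1(C)C
F10 | step 1 | (S)-α-ionol, (3E)-4-[(1S)-2,6,6-trimethylcyclohex-2-en-1-yl]but-3-en-2-ol (both carbinol epimers) | CC(O)/C=C/[C@@H]1C(C)=CCCC1(C)C
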